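**Plan**

- Retrosynthesis: the benzyl and silyl groups come off last; the C3 carbinol goes back to an aryl ketone and the C2 methyl ether to a phenol; ring A (C1 CO2H, C2 OMe, C3 side chain, C6 O-aryl) is opened at C4–C5 and C2–C3; the diaryl ether C6–O bond is cut on the open-chain piece.
- Enabling feature: in ring A, C5–C6–C1–C2 with the ether oxygen on C6, the carboxyl carbon on C1 and the oxygen on C2 are the skeleton of a γ-enolised aryloxyethylidene malonate (a 3-aryloxy vinylketene acetal), and C3–C4 with the side-chain carbonyl are a terminal ynone.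
- Forward: ring B is taken from creosol and made into a hindered phenol (5 steps), joined to a chloroethylidene malonate by addition–elimination and converted to the silyl diene; cycloaddition–aromatisation with the ynone (3 steps from 3-hydroxy-3-methylbutanoic acid) then builds ring A with its four contiguous substituents.
- Stereochemistry: the single (R) centre is set after ring formation by oxazaborolidine-catalysed borane reduction of the ring-bound ketone; no later step touches it.
- Endgame: O-methylation, reduction, fluoride desilylation, hydrogenolysis.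

Key step: step 13

Abbreviation: ArB = 2-(benzyloxy)-4-methyl-6-{[tri(propan-2-yl)silyl]oxymethyl}phenyl (protected ring B); ring A is numbered as in the target (C1 carries the carboxyl).
Remark: the ketene acetal geometry of 19 has no consequence (C2 loses one oxygen substituent on aromatisation) and is left undefined; phenoxides formed reversibly by K2CO3 and alkoxide or borate forms of a product that only await work-up are not numbered.

**Route**

Step 1
Reactants: 1 2-methoxy-4-methylphenol (creosol)
Product: 2 2-hydroxy-3-methoxy-5-methylbenzaldehyde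
Conditions: MgCl2, Et3N, paraformaldehyde, MeCN, reflux; 1 M HCl work-up
Reagents that add atoms: paraformaldehyde (as formaldehyde), C=O
Why: Magnesium-phenoxide-directed ortho-formylation (Casnati–Skattebøl) should deliver the formyl group only to the one free position ortho to the hydroxyl, the para position being blocked by methyl.

Step 2
Reactants: 2 2-hydroxy-3-methoxy-5-methylbenzaldehyde
Product: 3 2,3-dihydroxy-5-methylbenzaldehyde
Conditions: BBr3, CH2Cl2, −78 → 0 °C; H2O
Reagents that add atoms: none
Why: Lewis-acid cleavage of the aryl methyl ether with BBr3 is the standard conversion of o-vanillin-type aldehydes into 2,3-dihydroxybenzaldehydes and leaves the formyl group intact.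

Step 3
Reactants: 3 2,3-dihydroxy-5-methylbenzaldehyde
Product: 5 3-(benzyloxy)-2-hydroxy-5-methylbenzaldehyde, via disodium dianion 4 (not isolated)
Conditions: NaH (2.2 equiv), DMSO, 23 °C; BnBr (1.0 equiv), 23 °C; then 1 M HCl
Reagents that add atoms: benzyl bromide, BrCc1ccccc1
Why: In this Williamson etherification of the dianion the 2-phenoxide is chelated by and delocalised into the formyl group, so the 3-phenoxide is the more nucleophilic oxygen and should take the single equivalent of benzyl bromide, as is known for 2,3-dihydroxybenzaldehyde.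

Step 4
Reactants: 5 3-(benzyloxy)-2-hydroxy-5-methylbenzaldehyde
Product: 6 2-(benzyloxy)-6-(hydroxymethyl)-4-methylphenol
Conditions: NaBH4, MeOH, 0 °C
Reagents that add atoms: none
Why: Borohydride reduction of a salicylaldehyde to the salicyl alcohol is routine and touches neither the benzyl ether nor the ring.

Step 5
Reactants: 6 2-(benzyloxy)-6-(hydroxymethyl)-4-methylphenol
Product: 7 2-(benzyloxy)-4-methyl-6-{[tri(propan-2-yl)silyl]oxymethyl}phenol (ArB–OH)
Conditions: iPr3SiCl (1.05 equiv), imidazole, CH2Cl2, 0 → 23 °C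
Reagents that add atoms: chlorotri(propan-2-yl)silane, CC(C)[Si](Cl)(C(C)C)C(C)C
Why: Selective silylation of the primary benzylic alcohol in the presence of a flanked, hydrogen-bonded phenol is well precedented for salicyl alcohols, and the bulky silyl group should survive the amide base, carbonate and borane steps ahead.

Step 6
Reactants: 8 dibenzyl propanedioate (dibenzyl malonate)
Product: 9 dibenzyl 2-acetylpropanedioate
Conditions: MgCl2, Et3N (2 equiv), AcCl, MeCN, 0 → 23 °C; 1 M HCl work-up
Reagents that add atoms: acetyl chloride, CC(=O)Cl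
Why: Magnesium-enolate C-acylation of malonates (Rathke conditions) gives acylmalonates cleanly because the chelated product enolate resists further acylation.

Step 7
Reactants: 9 dibenzyl 2-acetylpropanedioate
Product: 10 dibenzyl 2-(1-chloroethylidene)propanedioate
Conditions: POCl3, Bu3N, 70 °C; ice-water work-up
Reagents that add atoms: phosphoryl chloride, O=P(Cl)(Cl)Cl
Why: Chlorodehydroxylation of the enolised β-dicarbonyl to the vinylogous acid chloride with POCl3 and a tertiary amine is established for dialkyl acetylmalonates.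

Step 8
Reactants: 7 ArB–OH; 10 dibenzyl 2-(1-chloroethylidene)propanedioate
Product: 11 dibenzyl 2-[1-(ArB-oxy)ethylidene]propanedioate
Conditions: K2CO3, MeCN, 23 → 50 °C
Reagents that add atoms: none
Why: Nucleophilic vinylic substitution by addition–elimination of the phenoxide on the doubly activated β-chloroalkylidene malonate forms the hindered aryl–O–C6 bond on an open-chain carbon, the known route from phenols to aryloxyalkylidene malonates.

Step 9
Reactants: 12 3-hydroxy-3-methylbutanoic acid
Product: 14 3-hydroxy-N-methoxy-N,3-dimethylbutanamide, via acyl imidazole 13 (not isolated)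
Conditions: 1,1'-carbonyldiimidazole, CH2Cl2, 0 → 23 °C; then MeNH(OMe)·HCl, 23 °C
Reagents that add atoms: N,O-dimethylhydroxylamine hydrochloride, CNOC.Cl
Why: Carbonyldiimidazole-mediated amidation gives the Weinreb amide, and the tertiary hydroxyl is too hindered to compete for the acyl imidazole.

Step 10
Reactants: 14 3-hydroxy-N-methoxy-N,3-dimethylbutanamide
Product: 15 N-methoxy-N,3-dimethyl-3-(triethylsilyloxy)butanamide
Conditions: Et3SiOTf, 2,6-lutidine, CH2Cl2, −78 → 0 °C
Reagents that add atoms: triethylsilyl trifluoromethanesulfonate, CC[Si](CC)(CC)OS(=O)(=O)C(F)(F)F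
Why: Silyl triflate with a hindered pyridine base is the standard O-silylation of tertiary alcohols.

Step 11
Reactants: 15 N-methoxy-N,3-dimethyl-3-(triethylsilyloxy)butanamide
Product: 17 5-methyl-5-(triethylsilyloxy)hex-1-yn-3-one, via magnesium hemiaminal chelate 16 (not isolated)
Conditions: HC≡CMgBr (0.5 M in THF), THF, 0 °C; inverse quench into cold 10% aq. citric acid
Reagents that add atoms: ethynylmagnesium bromide, C#C[Mg]Br
Why: In this Weinreb ketone synthesis the stable chelate 16 prevents a second addition, and the inverse acidic quench protonates the liberated amine before it can add to the ynone.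

Step 12
Reactants: 11 dibenzyl 2-[1-(ArB-oxy)ethylidene]propanedioate
Product: 19 benzyl 3-(ArB-oxy)-2-[benzyloxy(trimethylsilyloxy)methylidene]but-3-enoate, via lithium dienolate 18 (not isolated)
Conditions: LiN(iPr)2 (LDA, 1.1 equiv), THF, −78 °C; Me3SiCl (1.5 equiv), −78 → 0 °C; evaporate, take up in pentane, filter under argon; used crude
Reagents that add atoms: chlorotrimethylsilane, C[Si](C)(C)Cl
Why: The γ-methyl group carries the only acidic hydrogens of the alkylidene malonate, so kinetic γ-deprotonation gives the cross-conjugated dienolate, and O-silylation of this malonate-type enolate gives the vinylketene silyl acetal.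

Step 13
Reactants: 19 benzyl 3-(ArB-oxy)-2-[benzyloxy(trimethylsilyloxy)methylidene]but-3-enoate; 17 5-methyl-5-(triethylsilyloxy)hex-1-yn-3-one
Product: 22 benzyl 6-(ArB-oxy)-2-hydroxy-3-[3-methyl-3-(triethylsilyloxy)butanoyl]benzoate, via cycloadduct 20 (not isolated), via aryl trimethylsilyl ether 21 (not isolated)
Conditions: 19 (about 1.3 equiv), PhMe, 23 → 80 °C; then 10% aq. citric acid, THF, 0 °C
Reagents that add atoms: none
Why: Proposed new method: the ketene-acetal oxygens on C2 and the aryloxy group on C6 both push electron density to the CH2 terminus C5 of 19, which should attack the unsubstituted β-carbon C4 of ynone 17 while the acetal carbon C2 bonds to the acyl-bearing alkyne carbon C3, either in one asynchronous Diels–Alder event or by vinylogous Mukaiyama–Michael addition and collapse of the zwitterion; the closest known reaction type is the Diels–Alder/aromatisation of 1-alkoxy-1-silyloxybuta-1,3-dienes (vinylketene silyl acetals) with acetylenic ketones and esters to give salicylates, not yet shown for a malonate-derived diene with a 2-ester and a 3-aryloxy group. Ring A closes in the [4+2] mode, all six ring atoms coming from the two open-chain partners, to give cyclohexa-1,4-diene 20. The benzyl silyl ketal at C2 of 20 should then lose benzyl alcohol by 1,4-elimination with a C5 hydrogen to give aryl silyl ether 21, whose O–Si bond the dilute acid wash hydrolyses to the chelated phenol 22. No stereocentre is formed, because the sp3 ring carbons of 20 become aromatic. The step needs head-to-tail regiochemistry and bonding through C5, not through the malonate α-carbon C1; the matched donor/acceptor polarisation, the fully substituted and hindered C1, and Lewis-acid-free thermal conditions that favour cycloaddition should secure both.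

Step 14
Reactants: 22 benzyl 6-(ArB-oxy)-2-hydroxy-3-[3-methyl-3-(triethylsilyloxy)butanoyl]benzoate
Product: 23 benzyl 6-(ArB-oxy)-2-methoxy-3-[3-methyl-3-(triethylsilyloxy)butanoyl]benzoate
Conditions: MeI, K2CO3, DMF, 23 °C
Reagents that add atoms: iodomethane, CI
Why: Williamson O-methylation of the acidic, doubly chelated phenol proceeds with carbonate, which is too weak to enolise the ketone toward β-elimination of the silyloxy group.

Step 15
Reactants: 23 benzyl 6-(ArB-oxy)-2-methoxy-3-[3-methyl-3-(triethylsilyloxy)butanoyl]benzoate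
Product: 24 benzyl 6-(ArB-oxy)-3-[(1R)-1-hydroxy-3-methyl-3-(triethylsilyloxy)butyl]-2-methoxybenzoate
Conditions: (S)-2-methyl-CBS-oxazaborolidine (20 mol %), BH3·SMe2, THF, −20 °C; MeOH quench
Reagents that add atoms: none
Why: In this Corey–Bakshi–Shibata reduction the (S)-oxazaborolidine–borane complex binds the ketone with the aryl group as the large substituent and delivers hydride to the face that gives the (R)-carbinol, the same sense as acetophenone to (R)-1-phenylethanol, while the hindered benzyl ester is inert to borane at this temperature.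

Step 16
Reactants: 24 benzyl 6-(ArB-oxy)-3-[(1R)-1-hydroxy-3-methyl-3-(triethylsilyloxy)butyl]-2-methoxybenzoate
Product: 25 benzyl 6-[2-(benzyloxy)-6-(hydroxymethyl)-4-methylphenoxy]-3-[(1R)-1,3-dihydroxy-3-methylbutyl]-2-methoxybenzoate
Conditions: Bu4NF (3 equiv), THF, 0 → 23 °C
Reagents that add atoms: none
Why: Fluoride-mediated desilylation removes both silyl ethers under non-acidic conditions, which spares the ionisation-prone benzylic carbinol (ortho-methoxy, para-aryloxy) and its configuration.

Step 17
Reactants: 25 benzyl 6-[2-(benzyloxy)-6-(hydroxymethyl)-4-methylphenoxy]-3-[(1R)-1,3-dihydroxy-3-methylbutyl]-2-methoxybenzoate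
Product: 26 3-[(1R)-1,3-dihydroxy-3-methylbutyl]-6-[2-hydroxy-6-(hydroxymethyl)-4-methylphenoxy]-2-methoxybenzoic acid (CNP0452050.1)
Conditions: H2 (1 atm), 10% Pd/C, EtOAc, 23 °C; stopped after uptake of two equivalents
Reagents that add atoms: none
Why: Catalytic hydrogenolysis cleaves the hindered benzyl ester and the aryl benzyl ether regardless of steric crowding, and neutral ethyl acetate with controlled hydrogen uptake should leave the benzylic C–OH bonds and the stereocentre untouched.

**Compound list**

1 | 2-methoxy-4-methylphenol (creosol) | Cc1ccc(O)c(OC)c1 | starting material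
2 | 2-hydroxy-3-methoxy-5-methylbenzaldehyde | Cc1cc(C=O)c(O)c(OC)c1 | intermediate
3 | 2,3-dihydroxy-5-methylbenzaldehyde | Cc1cc(C=O)c(O)c(O)c1 | intermediate
4 | disodium 3-formyl-5-methylbenzene-1,2-diolate | [Na+].[Na+].Cc1cc(C=O)c([O-])c([O-])c1 | intermediate (not isolated)
5 | 3-(benzyloxy)-2-hydroxy-5-methylbenzaldehyde | Cc1cc(C=O)c(O)c(OCc2ccccc2)c1 | intermediate
6 | 2-(benzyloxy)-6-(hydroxymethyl)-4-methylphenol | Cc1cc(CO)c(O)c(OCc2ccccc2)c1 | intermediate
7 | 2-(benzyloxy)-4-methyl-6-{[tri(propan-2-yl)silyl]oxymethyl}phenol (ArB–OH) | Cc1cc(CO[Si](C(C)C)(C(C)C)C(C)C)c(O)c(OCc2ccccc2)c1 | intermediate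
8 | dibenzyl propanedioate (dibenzyl malonate) | O=C(CC(=O)OCc1ccccc1)OCc1ccccc1 | starting material
9 | dibenzyl 2-acetylpropanedioate | CC(=O)C(C(=O)OCc1ccccc1)C(=O)OCc1ccccc1 | intermediate
10 | dibenzyl 2-(1-chloroethylidene)propanedioate | CC(Cl)=C(C(=O)OCc1ccccc1)C(=O)OCc1ccccc1 | intermediate
11 | dibenzyl 2-[1-(ArB-oxy)ethylidene]propanedioate | CC(Oc1c(OCc2ccccc2)cc(C)cc1CO[Si](C(C)C)(C(C)C)C(C)C)=C(C(=O)OCc1ccccc1)C(=O)OCc1ccccc1 | intermediate
12 | 3-hydroxy-3-methylbutanoic acid | CC(C)(O)CC(=O)O | starting material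
13 | 3-hydroxy-1-(imidazol-1-yl)-3-methylbutan-1-one (acyl imidazole) | CC(C)(O)CC(=O)n1ccnc1 | intermediate (not isolated)
14 | 3-hydroxy-N-methoxy-N,3-dimethylbutanamide | CON(C)C(=O)CC(C)(C)O | intermediate
15 | N-methoxy-N,3-dimethyl-3-(triethylsilyloxy)butanamide | CC[Si](CC)(CC)OC(C)(C)CC(=O)N(C)OC | intermediate
16 | bromomagnesium alkoxide of the ethynyl hemiaminal (tetrahedral chelate) | C#CC(O[Mg]Br)(CC(C)(C)O[Si](CC)(CC)CC)N(C)OC | intermediate (not isolated)
17 | 5-methyl-5-(triethylsilyloxy)hex-1-yn-3-one | C#CC(=O)CC(C)(C)O[Si](CC)(CC)CC | intermediate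
18 | lithium dienolate of 11 | [Li+].C=C(Oc1c(OCc2ccccc2)cc(C)cc1CO[Si](C(C)C)(C(C)C)C(C)C)C(C(=O)OCc1ccccc1)=C([O-])OCc1ccccc1 | intermediate (not isolated)
19 | benzyl 3-(ArB-oxy)-2-[benzyloxy(trimethylsilyloxy)methylidene]but-3-enoate (ketene acetal geometry undefined) | C=C(Oc1c(OCc2ccccc2)cc(C)cc1CO[Si](C(C)C)(C(C)C)C(C)C)C(C(=O)OCc1ccccc1)=C(OCc1ccccc1)O[Si](C)(C)C | intermediate
20 | benzyl 2-(ArB-oxy)-6-benzyloxy-5-[3-methyl-3-(triethylsilyloxy)butanoyl]-6-(trimethylsilyloxy)cyclohexa-1,4-diene-1-carboxylate (racemic at the ketal carbon) | O=C(OCc1ccccc1)C1=C(Oc2c(OCc3ccccc3)cc(C)cc2CO[Si](C(C)C)(C(C)C)C(C)C)CC=C(C(=O)CC(C)(C)O[Si](CC)(CC)CC)C1(OCc1ccccc1)O[Si](C)(C)C | intermediate (not isolated)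
21 | benzyl 6-(ArB-oxy)-3-[3-methyl-3-(triethylsilyloxy)butanoyl]-2-(trimethylsilyloxy)benzoate | C[Si](C)(C)Oc1c(C(=O)CC(C)(C)O[Si](CC)(CC)CC)ccc(Oc2c(OCc3ccccc3)cc(C)cc2CO[Si](C(C)C)(C(C)C)C(C)C)c1C(=O)OCc1ccccc1 | intermediate (not isolated)
22 | benzyl 6-(ArB-oxy)-2-hydroxy-3-[3-methyl-3-(triethylsilyloxy)butanoyl]benzoate | Oc1c(C(=O)CC(C)(C)O[Si](CC)(CC)CC)ccc(Oc2c(OCc3ccccc3)cc(C)cc2CO[Si](C(C)C)(C(C)C)C(C)C)c1C(=O)OCc1ccccc1 | intermediate
23 | benzyl 6-(ArB-oxy)-2-methoxy-3-[3-methyl-3-(triethylsilyloxy)butanoyl]benzoate | COc1c(C(=O)CC(C)(C)O[Si](CC)(CC)CC)ccc(Oc2c(OCc3ccccc3)cc(C)cc2CO[Si](C(C)C)(C(C)C)C(C)C)c1C(=O)OCc1ccccc1 | intermediate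
24 | benzyl 6-(ArB-oxy)-3-[(1R)-1-hydroxy-3-methyl-3-(triethylsilyloxy)butyl]-2-methoxybenzoate | COc1c([C@H](O)CC(C)(C)O[Si](CC)(CC)CC)ccc(Oc2c(OCc3ccccc3)cc(C)cc2CO[Si](C(C)C)(C(C)C)C(C)C)c1C(=O)OCc1ccccc1 | intermediate
25 | benzyl 6-[2-(benzyloxy)-6-(hydroxymethyl)-4-methylphenoxy]-3-[(1R)-1,3-dihydroxy-3-methylbutyl]-2-methoxybenzoate | COc1c([C@H](O)CC(C)(C)O)ccc(Oc2c(OCc3ccccc3)cc(C)cc2CO)c1C(=O)OCc1ccccc1 | intermediate
26 | 3-[(1R)-1,3-dihydroxy-3-methylbutyl]-6-[2-hydroxy-6-(hydroxymethyl)-4-methylphenoxy]-2-methoxybenzoic acid (CNP0452050.1) | COc1c([C@H](O)CC(C)(C)O)ccc(Oc2c(O)cc(C)cc2CO)c1C(=O)O | target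

**Step count**

Total steps: 17. Longest linear sequence: 12 (steps 1–5, 8, 12–17).

**Steps most likely to fail**

1. Step 13 (proposed new method). The ester-deactivated diene may react too slowly, so that the ynone oligomerises or the ketene acetal is lost before ring closure, or bonding may occur through C1 in a Mukaiyama–Michael sense and give an open-chain adduct that cannot aromatise. Fallback by known chemistry, setting out from phenol 7 and returning at triol 25:
   - Purchased 2-fluoro-6-hydroxybenzoic acid F1 is esterified (BnBr, KHCO3, DMF) to benzyl 2-fluoro-6-hydroxybenzoate F2.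
   - Magnesium-mediated ortho-formylation (MgCl2, Et3N, paraformaldehyde) at the only free ortho position gives benzyl 6-fluoro-3-formyl-2-hydroxybenzoate F3, and O-methylation (MeI, K2CO3) gives benzyl 6-fluoro-3-formyl-2-methoxybenzoate F4.
   - The fluorine of F4 is para to the formyl group and ortho to the ester, so nucleophilic aromatic substitution by 7 (K2CO3, DMF, 60 °C) should give benzyl 6-(ArB-oxy)-3-formyl-2-methoxybenzoate F5.
   - Asymmetric methallylboration with B-methallyldiisopinocampheylborane of the (+)-Ipc series (from (−)-α-pinene, the enantiomer that attacks the Re face of aryl aldehydes; Et2O, −78 °C, ethanolamine work-up) gives benzyl 6-(ArB-oxy)-3-[(1R)-1-hydroxy-3-methylbut-3-enyl]-2-methoxybenzoate F6.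
   - Mukaiyama hydration of the 1,1-disubstituted alkene (Co(acac)2, PhSiH3, O2, THF) gives benzyl 6-(ArB-oxy)-3-[(1R)-1,3-dihydroxy-3-methylbutyl]-2-methoxybenzoate F7, and Bu4NF removes the silyl group to reach 25.

2. Step 12. Silylation of the stabilised lithium dienolate may be incomplete or occur on carbon, and the ketene acetal may hydrolyse while lithium salts are removed, returning mixtures of 11 and its deconjugated isomer. Fallback, setting out from 11 and returning at diene 19:
   - The dienolate 18 is protonated kinetically at the α-carbon (AcOH, THF, −78 °C) to give the isolable, deconjugated dibenzyl 2-[1-(ArB-oxy)ethenyl]propanedioate F8.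
   - Its acidic malonate C–H is soft-enolised (Et3N, Me3SiOTf, CH2Cl2, 0 °C) and the amine-free, salt-free solution of 19 is used directly in step 13.

3. Step 17. Hydrogenolysis may over-reduce: the secondary benzylic C–O bond is activated by the ortho-methoxy and para-aryloxy groups and may be cleaved along with the two benzyl groups. Fallback, setting out from ketone 23 and returning at target 26:
   - The benzyl groups are removed while the benzylic carbon is still a ketone (H2, 10% Pd/C, EtOAc) to give 6-(2-hydroxy-4-methyl-6-{[tri(propan-2-yl)silyl]oxymethyl}phenoxy)-2-methoxy-3-[3-methyl-3-(triethylsilyloxy)butanoyl]benzoic acid F9.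
   - Asymmetric transfer hydrogenation, which tolerates free acids and phenols (RuCl[(R,R)-TsDPEN](p-cymene), HCO2H/Et3N, 30 °C), gives the (R)-carbinol 3-[(1R)-1-hydroxy-3-methyl-3-(triethylsilyloxy)butyl]-6-(2-hydroxy-4-methyl-6-{[tri(propan-2-yl)silyl]oxymethyl}phenoxy)-2-methoxybenzoic acid F10.
   - Bu4NF then gives 26.

**Further compounds**

F1 | step 13 | 2-fluoro-6-hydroxybenzoic acid (purchased) | O=C(O)c1c(O)cccc1F
F2 | step 13 | benzyl 2-fluoro-6-hydroxybenzoate | O=C(OCc1ccccc1)c1c(O)cccc1F
F3 | step 13 | benzyl 6-fluoro-3-formyl-2-hydroxybenzoate | O=Cc1ccc(F)c(C(=O)OCc2ccccc2)c1O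
F4 | step 13 | benzyl 6-fluoro-3-formyl-2-methoxybenzoate | COc1c(C=O)ccc(F)c1C(=O)OCc1ccccc1
F5 | step 13 | benzyl 6-(ArB-oxy)-3-formyl-2-methoxybenzoate | COc1c(C=O)ccc(Oc2c(OCc3ccccc3)cc(C)cc2CO[Si](C(C)C)(C(C)C)C(C)C)c1C(=O)OCc1ccccc1
F6 | step 13 | benzyl 6-(ArB-oxy)-3-[(1R)-1-hydroxy-3-methylbut-3-enyl]-2-methoxybenzoate | COc1c([C@H](O)CC(C)=C)ccc(Oc2c(OCc3ccccc3)cc(C)cc2CO[Si](C(C)C)(C(C)C)C(C)C)c1C(=O)OCc1ccccc1
F7 | step 13 | benzyl 6-(ArB-oxy)-3-[(1R)-1,3-dihydroxy-3-methylbutyl]-2-methoxybenzoate | COc1c([C@H](O)CC(C)(C)O)ccc(Oc2c(OCc3ccccc3)cc(C)cc2CO[Si](C(C)C)(C(C)C)C(C)C)c1C(=O)OCc1ccccc1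
F8 | step 12 | dibenzyl 2-[1-(ArB-oxy)ethenyl]propanedioate | C=C(Oc1c(OCc2ccccc2)cc(C)cc1CO[Si](C(C)C)(C(C)C)C(C)C)C(C(=O)OCc1ccccc1)C(=O)OCc1ccccc1
F9 | step 17 | 6-(2-hydroxy-4-methyl-6-{[tri(propan-2-yl)silyl]oxymethyl}phenoxy)-2-methoxy-3-[3-methyl-3-(triethylsilyloxy)butanoyl]benzoic acid | COc1c(C(=O)CC(C)(C)O[Si](CC)(CC)CC)ccc(Oc2c(O)cc(C)cc2CO[Si](C(C)C)(C(C)C)C(C)C)c1C(=O)O
F10 | step 17 | 3-[(1R)-1-hydroxy-3-methyl-3-(triethylsilyloxy)butyl]-6-(2-hydroxy-4-methyl-6-{[tri(propan-2-yl)silyl]oxymethyl}phenoxy)-2-methoxybenzoic acid | COc1c([C@H](O)CC(C)(C)O[Si](CC)(CC)CC)ccc(Oc2c(O)cc(C)cc2CO[Si](C(C)C)(C(C)C)C(C)C)c1C(=O)O
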